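**Strategy.** The 1,2-dioxane is closed last at its quaternary C6–O bond. C6 stands in a 1,4 relation to the side-chain ketone (C6–CH2–CH2–C=O), so C6 is made the donor carbon of an acylcyclopropane cut out of geraniol (asymmetric Simmons–Smith). In the key step a (3S)-hydroperoxide, set by syn-crotylboration and SN2 perhydrolysis, opens this cyclopropane in a Lewis-acid-mediated homo-Michael reaction: the extra C6–C bond, absent from the target, is cleaved with inversion, which fixes C6, closes the ring (6-exo-tet) and releases the CH2CH2C(=O) chain without leaving any residual functional group. A ketophosphonate activates the cyclopropane and later delivers the exo-methylene ketone.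

Key step: step 11

Remark on locants: target ring locants are used throughout (O1, O2, C3–H, C4, C5, quaternary C6); C2′ is the propanoate α-carbon and Cα–Cβ–Cγ(=O)–Cδ is the chain on C6.

Assumption: the (4R,5R)-dioxaborolane and the (+)-α-pinene-derived crotylborane are taken to show the facial sense they show on cinnamyl alcohol and on simple aliphatic aldehydes (otherwise the enantiomeric reagent is used); the phosphonate-bearing carbon Cδ is carried as an epimer mixture because it becomes sp2.

**Step 1**
Reactants: 1 ethyl 5-bromopentanoate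
Product: 3 6-bromo-2-methylhexan-2-ol, via 6-bromohexan-2-one 2 (not isolated)
Conditions: MeMgBr (2.2 equiv), THF, −20 → 0 °C; aq NH4Cl
Reagents that add atoms: methylmagnesium bromide, C[Mg]Br
Why: Double Grignard addition to the ester through ketone 2 should give the tertiary alcohol, the primary bromide being inert to MeMgBr at this temperature.

**Step 2**
Reactants: 3 6-bromo-2-methylhexan-2-ol
Product: 4 [(6-bromo-2-methylhexan-2-yl)oxy]triethylsilane
Conditions: TESOTf, 2,6-lutidine, CH2Cl2, 0 °C
Reagents that add atoms: triethylsilyl trifluoromethanesulfonate, CC[Si](CC)(CC)OS(=O)(=O)C(F)(F)F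
Why: Silyl triflate with a hindered pyridine base is the standard silylation of a tertiary alcohol, which must be masked against the bases and the Lewis acid used later.

**Step 3**
Reactants: 4 [(6-bromo-2-methylhexan-2-yl)oxy]triethylsilane
Product: 5 diethyl {5-methyl-5-[(triethylsilyl)oxy]hexyl}phosphonate
Conditions: P(OEt)3 (neat, 3 equiv), 150 °C, EtBr distilled off
Reagents that add atoms: triethyl phosphite, CCOP(OCC)OCC
Why: Michaelis–Arbuzov reaction of a primary bromide with triethyl phosphite should give the phosphonate, volatile bromoethane leaving the melt.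

**Step 4**
Reactants: 6 geraniol
Product: 7 [(1S,2S)-2-methyl-2-(4-methylpent-3-en-1-yl)cyclopropyl]methanol
Conditions: Zn(CH2I)2·DME (Et2Zn, CH2I2, DME), (4R,5R)-2-butyl-N,N,N′,N′-tetramethyl-1,3,2-dioxaborolane-4,5-dicarboxamide (1.2 equiv), CH2Cl2, −10 °C → rt
Reagents that add atoms: diiodomethane, ICI
Why: Charette asymmetric Simmons–Smith cyclopropanation, in which the zinc alkoxide bound to the chiral dioxaborolane directs CH2 to one face of the allylic alkene and the stereospecific syn addition preserves the E geometry, should set both cyclopropane centres, the quaternary one (future C6) as S.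

**Step 5**
Reactants: 7 [(1S,2S)-2-methyl-2-(4-methylpent-3-en-1-yl)cyclopropyl]methanol
Product: 8 (1S,2S)-2-methyl-2-(4-methylpent-3-en-1-yl)cyclopropane-1-carboxylic acid
Conditions: TEMPO (cat.), PhI(OAc)2 (2.2 equiv), MeCN/H2O 1:1, rt
Reagents that add atoms: water, O
Why: Oxoammonium (TEMPO/PhI(OAc)2) oxidation in aqueous acetonitrile carries a primary alcohol through the aldehyde hydrate to the acid without touching the trisubstituted alkene or the cyclopropane centres.

**Step 6**
Reactants: 8 (1S,2S)-2-methyl-2-(4-methylpent-3-en-1-yl)cyclopropane-1-carboxylic acid; 5 diethyl {5-methyl-5-[(triethylsilyl)oxy]hexyl}phosphonate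
Product: 10 diethyl {6-methyl-1-[(1S,2S)-2-methyl-2-(4-methylpent-3-en-1-yl)cyclopropyl]-1-oxo-6-[(triethylsilyl)oxy]heptan-2-yl}phosphonate (both epimers at the P-bearing carbon), via acyl imidazole 9 (not isolated)
Conditions: 8, CDI, THF, rt; added to lithiated 5 [5 (1.2 equiv), LDA (3.3 equiv), THF, −78 °C], −78 → −20 °C; aq NH4Cl
Reagents that add atoms: none
Why: Claisen-type acylation of an α-lithiophosphonate by an N-acylimidazole should stop at the ketone because the product is held as its enolate; the new phosphonate-bearing centre is left unassigned since it becomes sp2 in step 14.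

**Step 7**
Reactants: 10 cyclopropyl ketophosphonate
Product: 12 diethyl {6-methyl-1-[(1S,2S)-2-methyl-2-(3-oxopropyl)cyclopropyl]-1-oxo-6-[(triethylsilyl)oxy]heptan-2-yl}phosphonate, via ozonide 11 (not isolated)
Conditions: O3, CH2Cl2, −78 °C; Me2S, −78 °C → rt
Reagents that add atoms: ozone, [O-][O+]=O
Why: Ozonolysis with reductive work-up cleaves the only alkene to the aldehyde (future C3), the cyclopropane and the keto form of the ketophosphonate being inert to ozone.

**Step 8**
Reactants: 12 aldehyde
Product: 14 diethyl {1-[(1S,2S)-2-[(3R,4R)-3-hydroxy-4-methylhex-5-en-1-yl]-2-methylcyclopropyl]-6-methyl-1-oxo-6-[(triethylsilyl)oxy]heptan-2-yl}phosphonate, via borinate ester 13 (not isolated)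
Conditions: (−)-(Z)-crotyl-B(Ipc)2 [cis-but-2-ene, n-BuLi, KOtBu, THF, −78 → −45 °C; (−)-Ipc2BOMe; BF3·OEt2, −78 °C], then 12, THF, −78 °C; NaBO3·4H2O, H2O, rt
Reagents that add atoms: (Z)-crotyldiisopinocampheylborane (from cis-but-2-ene and (+)-α-pinene-derived (−)-Ipc2BOMe), C/C=C\CB([C@@H]1C[C@@H]2C[C@H]([C@H]1C)C2(C)C)[C@@H]1C[C@@H]2C[C@H]([C@H]1C)C2(C)C
Why: Brown asymmetric crotylboration: the (Z)-crotylborane adds through a chair Zimmerman–Traxler transition state, the Z geometry giving the syn relation and the (+)-α-pinene-derived ligands selecting the si face of the aldehyde (3R,4R), and the aldehyde should react far faster than the hindered ketone at −78 °C.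

**Step 9**
Reactants: 14 syn-homoallylic alcohol
Product: 15 diethyl {6-methyl-1-[(1S,2S)-2-methyl-2-{(3R,4R)-4-methyl-3-[(methylsulfonyl)oxy]hex-5-en-1-yl}cyclopropyl]-1-oxo-6-[(triethylsilyl)oxy]heptan-2-yl}phosphonate
Conditions: MsCl, Et3N, CH2Cl2, −10 °C
Reagents that add atoms: methanesulfonyl chloride, CS(=O)(=O)Cl
Why: Sulfonylation of the secondary alcohol with retention should supply the leaving group for the inverting peroxide substitution.

**Step 10**
Reactants: 15 mesylate
Product: 16 diethyl {1-[(1S,2S)-2-[(3S,4R)-3-hydroperoxy-4-methylhex-5-en-1-yl]-2-methylcyclopropyl]-6-methyl-1-oxo-6-[(triethylsilyl)oxy]heptan-2-yl}phosphonate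
Conditions: 50 % aq H2O2 (excess), KOH, MeOH, 0 °C → rt
Reagents that add atoms: hydrogen peroxide, OO
Why: SN2 displacement of a secondary sulfonate by hydroperoxide anion, a strong α-effect nucleophile of low basicity, is the classical route to secondary alkyl hydroperoxides and should invert C3 to S.

**Step 11**
Reactants: 16 (3S)-hydroperoxide carrying the acylcyclopropane
Product: 18 diethyl {1-[(3R,6S)-6-[(2R)-but-3-en-2-yl]-3-methyl-1,2-dioxan-3-yl]-8-methyl-3-oxo-8-[(triethylsilyl)oxy]nonan-4-yl}phosphonate (target locants: 3S,6R), via enol 17 (not isolated)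
Conditions: Sc(OTf)3 (20 mol %), 4 Å MS, CH2Cl2, −40 → 0 °C
Reagents that add atoms: none
Why: Proposed new method: Sc(III), chelated by the 1,3-ketophosphonate, polarises the cyclopropane bond between the acyl-bearing carbon and the fully substituted carbon (the only bond that places developing positive charge on a tertiary centre), and the terminal oxygen of the C3 hydroperoxide attacks that carbon from the face opposite the departing carbon, giving the metal enolate/enol 17, which is protonated to the ketone. The closest known reaction types are the inverting, SN2-like Lewis-acid ring openings of donor–acceptor cyclopropanes by heteroatom nucleophiles (also at quaternary donor carbons in annulations) and the intramolecular exo openings of epoxides and oxetanes by hydroperoxides that give 1,2-dioxanes; a hydroperoxide has not been used on a cyclopropyl ketone. The 1,2-dioxane closes in a 6-exo-tet mode, the cleaved C–C bond lying outside the new ring. C6 is set by inversion of the (S)-cyclopropane carbon installed in step 4, which places the side chain cis and the methyl trans to the C3 substituent, while C3 and C2′ are untouched and the second cyclopropane centre is erased as CH2. The step needs backside capture at the quaternary carbon to be faster than free ionisation, Cloke–Wilson closure to a dihydrofuran or proton loss; the tethered α-effect nucleophile, the non-ionising solvent and the low temperature are meant to secure this, and attack at the cyclopropane CH2 would need a seven-membered ring with no cation stabilisation.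

**Step 12**
Reactants: 18 vinyl dioxane
Product: 21 (2S)-2-[(3S,6R)-6-{4-(diethoxyphosphoryl)-8-methyl-3-oxo-8-[(triethylsilyl)oxy]nonyl}-6-methyl-1,2-dioxan-3-yl]propanoic acid, via ozonide 19 (not isolated), via aldehyde 20 (not isolated)
Conditions: O3, CH2Cl2, −78 °C; Me2S, −78 °C → rt; then NaClO2, NaH2PO4, 2-methylbut-2-ene, t-BuOH/H2O, 0 °C
Reagents that add atoms: ozone, [O-][O+]=O; sodium chlorite, [Na+].[O-]Cl=O
Why: Ozonolysis of the only C=C followed by Pinnick oxidation should give the acid, dialkyl peroxides being inert to ozone, dimethyl sulfide and chlorite, and the buffered medium protecting the epimerisable C2′ aldehyde 20.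

**Step 13**
Reactants: 21 acid
Product: 22 methyl (2S)-2-{(3S,6R)-6-[4-(diethoxyphosphoryl)-8-hydroxy-8-methyl-3-oxononyl]-6-methyl-1,2-dioxan-3-yl}propanoate
Conditions: HCl (from AcCl, 0.5 equiv), MeOH, 0 °C → rt
Reagents that add atoms: methanol, CO
Why: Fischer esterification in methanolic HCl, which at the same time solvolyses the tertiary triethylsilyl ether, should leave the acid-stable dialkyl peroxide and the ketophosphonate intact.

**Step 14**
Reactants: 22 hydroxy ketophosphonate ester
Product: 24 aikupikoxide D, methyl (2S)-2-[(3S,6R)-6-(8-hydroxy-8-methyl-4-methylidene-3-oxononyl)-6-methyl-1,2-dioxan-3-yl]propanoate, via hydroxymethyl adduct 23 (not isolated)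
Conditions: 37 % aq CH2O, K2CO3, THF/H2O, 0 °C → rt
Reagents that add atoms: formaldehyde, C=O
Why: Horner–Wadsworth–Emmons olefination of the α-substituted β-ketophosphonate with formaldehyde under carbonate, too weak a base to enolise the β-peroxy ester, should place the exo-methylene group regiospecifically on the phosphonate carbon.

**Compound list**
1 | ethyl 5-bromopentanoate | CCOC(=O)CCCCBr | starting material
2 | 6-bromohexan-2-one | CC(=O)CCCCBr | intermediate (not isolated)
3 | 6-bromo-2-methylhexan-2-ol | CC(C)(O)CCCCBr | intermediate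
4 | [(6-bromo-2-methylhexan-2-yl)oxy]triethylsilane | CC[Si](CC)(CC)OC(C)(C)CCCCBr | intermediate
5 | diethyl {5-methyl-5-[(triethylsilyl)oxy]hexyl}phosphonate | CCOP(=O)(OCC)CCCCC(C)(C)O[Si](CC)(CC)CC | intermediate
6 | geraniol, (2E)-3,7-dimethylocta-2,6-dien-1-ol | CC(C)=CCC/C(C)=C/CO | starting material
7 | [(1S,2S)-2-methyl-2-(4-methylpent-3-en-1-yl)cyclopropyl]methanol | CC(C)=CCC[C@@]1(C)C[C@@H]1CO | intermediate
8 | (1S,2S)-2-methyl-2-(4-methylpent-3-en-1-yl)cyclopropane-1-carboxylic acid | CC(C)=CCC[C@@]1(C)C[C@@H]1C(=O)O | intermediate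
9 | 1-[(1S,2S)-2-methyl-2-(4-methylpent-3-en-1-yl)cyclopropanecarbonyl]-1H-imidazole | CC(C)=CCC[C@@]1(C)C[C@@H]1C(=O)n1ccnc1 | intermediate (not isolated)
10 | diethyl {6-methyl-1-[(1S,2S)-2-methyl-2-(4-methylpent-3-en-1-yl)cyclopropyl]-1-oxo-6-[(triethylsilyl)oxy]heptan-2-yl}phosphonate, epimers at the P-bearing carbon | CC(C)=CCC[C@@]1(C)C[C@@H]1C(=O)C(CCCC(C)(C)O[Si](CC)(CC)CC)P(=O)(OCC)OCC | intermediate
11 | ozonide of 10 (3,3-dimethyl-1,2,4-trioxolane carrying the cyclopropylethyl group at C5) | CC1(C)OOC(CC[C@@]2(C)C[C@@H]2C(=O)C(CCCC(C)(C)O[Si](CC)(CC)CC)P(=O)(OCC)OCC)O1 | intermediate (not isolated)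
12 | diethyl {6-methyl-1-[(1S,2S)-2-methyl-2-(3-oxopropyl)cyclopropyl]-1-oxo-6-[(triethylsilyl)oxy]heptan-2-yl}phosphonate | O=CCC[C@@]1(C)C[C@@H]1C(=O)C(CCCC(C)(C)O[Si](CC)(CC)CC)P(=O)(OCC)OCC | intermediate
13 | O-diisopinocampheylboryl (borinate) ester of alcohol 14 | C=C[C@@H](C)[C@H](OB([C@@H]1C[C@@H]2C[C@H]([C@H]1C)C2(C)C)[C@@H]1C[C@@H]2C[C@H]([C@H]1C)C2(C)C)CC[C@@]1(C)C[C@@H]1C(=O)C(CCCC(C)(C)O[Si](CC)(CC)CC)P(=O)(OCC)OCC | intermediate (not isolated)
14 | diethyl {1-[(1S,2S)-2-[(3R,4R)-3-hydroxy-4-methylhex-5-en-1-yl]-2-methylcyclopropyl]-6-methyl-1-oxo-6-[(triethylsilyl)oxy]heptan-2-yl}phosphonate | C=C[C@@H](C)[C@H](O)CC[C@@]1(C)C[C@@H]1C(=O)C(CCCC(C)(C)O[Si](CC)(CC)CC)P(=O)(OCC)OCC | intermediate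
15 | methanesulfonate of 14, (3R,4R)-4-methyl-3-[(methylsulfonyl)oxy]hex-5-en-1-yl on the (1S,2S)-cyclopropane | C=C[C@@H](C)[C@H](OS(C)(=O)=O)CC[C@@]1(C)C[C@@H]1C(=O)C(CCCC(C)(C)O[Si](CC)(CC)CC)P(=O)(OCC)OCC | intermediate
16 | diethyl {1-[(1S,2S)-2-[(3S,4R)-3-hydroperoxy-4-methylhex-5-en-1-yl]-2-methylcyclopropyl]-6-methyl-1-oxo-6-[(triethylsilyl)oxy]heptan-2-yl}phosphonate | C=C[C@@H](C)[C@@H](OO)CC[C@@]1(C)C[C@@H]1C(=O)C(CCCC(C)(C)O[Si](CC)(CC)CC)P(=O)(OCC)OCC | intermediate
17 | enol (Cβ=Cγ–OH) form of 18 | C=C[C@@H](C)[C@@H]1CC[C@](C)(CC=C(O)C(CCCC(C)(C)O[Si](CC)(CC)CC)P(=O)(OCC)OCC)OO1 | intermediate (not isolated)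
18 | diethyl {1-[(3R,6S)-6-[(2R)-but-3-en-2-yl]-3-methyl-1,2-dioxan-3-yl]-8-methyl-3-oxo-8-[(triethylsilyl)oxy]nonan-4-yl}phosphonate | C=C[C@@H](C)[C@@H]1CC[C@](C)(CCC(=O)C(CCCC(C)(C)O[Si](CC)(CC)CC)P(=O)(OCC)OCC)OO1 | intermediate
19 | ozonide of 18 (1,2,4-trioxolan-3-yl in place of the vinyl group) | C[C@H](C2OCOO2)[C@@H]1CC[C@](C)(CCC(=O)C(CCCC(C)(C)O[Si](CC)(CC)CC)P(=O)(OCC)OCC)OO1 | intermediate (not isolated)
20 | (2S)-2-[(3S,6R)-6-{4-(diethoxyphosphoryl)-8-methyl-3-oxo-8-[(triethylsilyl)oxy]nonyl}-6-methyl-1,2-dioxan-3-yl]propanal | O=C[C@@H](C)[C@@H]1CC[C@](C)(CCC(=O)C(CCCC(C)(C)O[Si](CC)(CC)CC)P(=O)(OCC)OCC)OO1 | intermediate (not isolated)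
21 | (2S)-2-[(3S,6R)-6-{4-(diethoxyphosphoryl)-8-methyl-3-oxo-8-[(triethylsilyl)oxy]nonyl}-6-methyl-1,2-dioxan-3-yl]propanoic acid | OC(=O)[C@@H](C)[C@@H]1CC[C@](C)(CCC(=O)C(CCCC(C)(C)O[Si](CC)(CC)CC)P(=O)(OCC)OCC)OO1 | intermediate
22 | methyl (2S)-2-{(3S,6R)-6-[4-(diethoxyphosphoryl)-8-hydroxy-8-methyl-3-oxononyl]-6-methyl-1,2-dioxan-3-yl}propanoate | COC(=O)[C@@H](C)[C@@H]1CC[C@](C)(CCC(=O)C(CCCC(C)(C)O)P(=O)(OCC)OCC)OO1 | intermediate
23 | formaldehyde adduct of 22 (hydroxymethyl group on the phosphonate carbon) | COC(=O)[C@@H](C)[C@@H]1CC[C@](C)(CCC(=O)C(CO)(CCCC(C)(C)O)P(=O)(OCC)OCC)OO1 | intermediate (not isolated)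
24 | aikupikoxide D, methyl (2S)-2-[(3S,6R)-6-(8-hydroxy-8-methyl-4-methylidene-3-oxononyl)-6-methyl-1,2-dioxan-3-yl]propanoate | COC(=O)[C@@H](C)[C@@H]1CC[C@](C)(CCC(=O)C(=C)CCCC(C)(C)O)OO1 | target

**Step count.** Total: 14 steps. Longest linear sequence: 12 steps (1 → 24 through steps 1–3 and 6–14); 11 steps from geraniol 6.

**Steps most likely to fail**

1. Step 11 (Proposed new method). Ionisation of the C6–C bond may outrun backside capture, so that the configuration at C6 is lost. The ketone oxygen may close instead (Cloke–Wilson isomerisation to a dihydrofuran), the tertiary cation may lose a proton, or the ring may not open at all. The fallback uses known chemistry only and sets out from mesylate 15. The cyclopropyl ketone is opened with anhydrous HBr (CH2Cl2, −40 °C; Markovnikov ring opening of a 2,2-dialkylcyclopropyl ketone) to the tertiary γ-bromo ketone mesylate F1. Silver-assisted perhydrolysis (AgOTf, ethereal H2O2, 0 °C) then gives the tertiary hydroperoxide mesylate F2. Cs2CO3 in DMF closes the 1,2-dioxane by intramolecular SN2 displacement of the C3 mesylate (6-exo-tet, inversion at C3). Because C6 passes through a cation in this sequence, 18 would be formed together with its C6 epimer F3, which is removed by chromatography. The route is rejoined at 18.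

2. Step 10. E2 elimination toward the allylic C2′–H (1,3-diene formation) may compete with substitution at the β-branched secondary carbon, and hydroperoxide anion may attack the ketone or the phosphonate ester during the long reaction time. The fallback sets out from mesylate 15 and uses a protected, less basic peroxide nucleophile. Alkylation of 2-methoxyprop-2-yl hydroperoxide (CsOH·H2O, DMF, 0 °C) gives, with inversion, the peroxyketal F4. Mild acid hydrolysis (AcOH/THF/H2O, rt) then releases the hydroperoxide, rejoining the route at 16.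

3. Step 14. Base may open the β-peroxy ester by retro-oxa-Michael (E1cB) cleavage or trigger Kornblum–DeLaMare fragmentation at C3–H, and the new enone may polymerise or add nucleophiles. The fallback sets out from acid 21 and methylenates at the carboxylate stage, where the α-carbon cannot be enolised. Treatment with K2CO3 and aqueous CH2O gives the silyl-protected enone acid F5. TMSCHN2 (MeOH/toluene, 0 °C) then gives the silyl-protected methyl ester F6, which avoids acidic methanol on the enone. HF·pyridine (THF, 0 °C) removes the silyl group and gives the target 24.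

Further compounds
F1 | step 11 | diethyl {7-bromo-7,11-dimethyl-10-(R)-[(methylsulfonyl)oxy]-4-oxo-... open-chain tertiary bromide: (3R,4R)-mesylate 15 with the cyclopropane opened to C6(CH3)(Br)–CH2–CH2–C(=O) | C=C[C@@H](C)[C@H](OS(C)(=O)=O)CCC(C)(Br)CCC(=O)C(CCCC(C)(C)O[Si](CC)(CC)CC)P(=O)(OCC)OCC
F2 | step 11 | tertiary hydroperoxide mesylate, F1 with OOH in place of Br | C=C[C@@H](C)[C@H](OS(C)(=O)=O)CCC(C)(OO)CCC(=O)C(CCCC(C)(C)O[Si](CC)(CC)CC)P(=O)(OCC)OCC
F3 | step 11 | C6 epimer of 18 (target locants 3S,6S) | C=C[C@@H](C)[C@@H]1CC[C@@](C)(CCC(=O)C(CCCC(C)(C)O[Si](CC)(CC)CC)P(=O)(OCC)OCC)OO1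
F4 | step 10 | 2-methoxyprop-2-yl peroxyketal of hydroperoxide 16 | C=C[C@@H](C)[C@@H](OOC(C)(C)OC)CC[C@@]1(C)C[C@@H]1C(=O)C(CCCC(C)(C)O[Si](CC)(CC)CC)P(=O)(OCC)OCC
F5 | step 14 | (2S)-2-[(3S,6R)-6-methyl-6-{8-methyl-4-methylidene-3-oxo-8-[(triethylsilyl)oxy]nonyl}-1,2-dioxan-3-yl]propanoic acid | OC(=O)[C@@H](C)[C@@H]1CC[C@](C)(CCC(=O)C(=C)CCCC(C)(C)O[Si](CC)(CC)CC)OO1
F6 | step 14 | methyl (2S)-2-[(3S,6R)-6-methyl-6-{8-methyl-4-methylidene-3-oxo-8-[(triethylsilyl)oxy]nonyl}-1,2-dioxan-3-yl]propanoate | COC(=O)[C@@H](C)[C@@H]1CC[C@](C)(CCC(=O)C(=C)CCCC(C)(C)O[Si](CC)(CC)CC)OO1
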